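**Retrosynthetic overview**
1. Rings A and B are bought intact (acetophenone 1, aldehyde 2). Ring C is the only ring built and is closed first, by O1–C2 bond formation (chalcone 3 → flavanone 4 → flavone 5).
2. C5–OH ⇒ C5–H of 5, by carbonyl-directed C–H oxygenation (trifluoroacetate 6, then phenol 7).
3. C6–OH of target 9 ⇒ C6–H of 7, by phenol-directed aerobic ortho-oxygenation through ortho-quinone 8 (the key, new C–O bond-forming step).
4. Both ring-A hydroxyls are therefore installed late as C–O bonds on a plain 7,8-dimethoxy ring, with no protecting groups.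

Assumption: the target (5,6-dihydroxy-7,8,3',4'-tetramethoxyflavone) has no stereocentre and is achiral, so no stereocontrol is needed; 1 and 2 are taken as inexpensive catalogue chemicals.

**Route**

Step 1
Reactants: 1 1-(2-hydroxy-3,4-dimethoxyphenyl)ethanone; 2 3,4-dimethoxybenzaldehyde
Product: 5 2-(3,4-dimethoxyphenyl)-7,8-dimethoxy-4H-chromen-4-one, via chalcone 3 (not isolated), via flavanone 4 (not isolated)
Conditions: pyrrolidine (0.5 equiv), I2 (10 mol%), DMSO, 150 °C, one pot
Reagents that add atoms: none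
Why: Pyrrolidine-mediated Claisen–Schmidt condensation gives the (E)-2'-hydroxychalcone, whose phenol closes ring C by 6-endo oxa-Michael addition (O1–C2 bond) to the racemic flavanone, and I2/DMSO dehydrogenation (alpha-iodination, loss of HI, DMSO as terminal oxidant) gives the flavone and erases the transient C2 stereocentre.

Step 2
Reactants: 5 2-(3,4-dimethoxyphenyl)-7,8-dimethoxy-4H-chromen-4-one
Product: 7 2-(3,4-dimethoxyphenyl)-5-hydroxy-7,8-dimethoxy-4H-chromen-4-one, via aryl trifluoroacetate 6 (not isolated)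
Conditions: [RuCl2(p-cymene)]2 (2.5 mol%), PhI(OCOCF3)2 (2.0 equiv), CF3CO2H/(CF3CO)2O, 80 °C; then H2O, rt
Reagents that add atoms: [bis(trifluoroacetoxy)iodo]benzene, O=C(OI(OC(=O)C(F)(F)F)c1ccccc1)C(F)(F)F
Why: Ketone-directed C–H oxygenation: the C4 carbonyl guides the divalent ruthenium catalyst to the peri C5–H (five-membered ruthenacycle), the hypervalent iodine oxidant triggers C–O reductive elimination to the aryl trifluoroacetate, which is shielded from over-oxidation until water cleaves it on work-up, while the protonated chromone deactivates both dimethoxyarene rings towards the oxidant.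

Step 3
Reactants: 7 2-(3,4-dimethoxyphenyl)-5-hydroxy-7,8-dimethoxy-4H-chromen-4-one
Product: 9 pebrellin (2-(3,4-dimethoxyphenyl)-5,6-dihydroxy-7,8-dimethoxy-4H-chromen-4-one), via ortho-quinone 8 (not isolated)
Conditions: [Cu(MeCN)4]PF6 (10 mol%), N,N'-di-tert-butylethylenediamine (20 mol%), O2 (1 atm), 4 Å MS, CH2Cl2, rt; then aq. Na2S2O4, rt
Reagents that add atoms: dioxygen, O=O
Why: Proposed new method: tyrosinase-type aerobic ortho-oxygenation of a carbonyl-chelated 5-hydroxyflavone, in which monovalent copper, the diamine and O2 form a side-on peroxo dicopper core (divalent copper) that binds the 5-phenolate once the hemilabile C4 carbonyl steps aside; the bound peroxide attacks C6, the only free ortho carbon (also ortho to the 7-OMe and para to O1, so the most nucleophilic carbon of ring A, while the para carbon C8 is blocked and ring B has no phenol to bind copper), giving a copper catecholate that is released as ortho-quinone 8, which frees the catalyst from the chelating product, and dithionite reduces 8 to the catechol; the closest known reaction type is the copper/diamine-catalysed aerobic ortho-oxygenation of simple, non-chelated phenols to ortho-quinones, which has not been shown on hydrogen-bonded peri-acyl phenols such as 5-hydroxyflavones.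

**Compound list**
1 | 1-(2-hydroxy-3,4-dimethoxyphenyl)ethanone (2'-hydroxy-3',4'-dimethoxyacetophenone) | CC(=O)c1ccc(OC)c(OC)c1O | starting material
2 | 3,4-dimethoxybenzaldehyde (veratraldehyde) | COc1ccc(C=O)cc1OC | starting material
3 | (E)-1-(2-hydroxy-3,4-dimethoxyphenyl)-3-(3,4-dimethoxyphenyl)prop-2-en-1-one (chalcone, formed in the flask) | COc1ccc(/C=C/C(=O)c2ccc(OC)c(OC)c2O)cc1OC | intermediate
4 | racemic 2-(3,4-dimethoxyphenyl)-7,8-dimethoxychroman-4-one (flavanone, formed in the flask) | COc1ccc(C2CC(=O)c3ccc(OC)c(OC)c3O2)cc1OC | intermediate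
5 | 2-(3,4-dimethoxyphenyl)-7,8-dimethoxy-4H-chromen-4-one (7,8,3',4'-tetramethoxyflavone) | COc1ccc(-c2cc(=O)c3ccc(OC)c(OC)c3o2)cc1OC | intermediate
6 | 2-(3,4-dimethoxyphenyl)-7,8-dimethoxy-4-oxo-4H-chromen-5-yl trifluoroacetate (formed in the flask) | COc1ccc(-c2cc(=O)c3c(OC(=O)C(F)(F)F)cc(OC)c(OC)c3o2)cc1OC | intermediate
7 | 2-(3,4-dimethoxyphenyl)-5-hydroxy-7,8-dimethoxy-4H-chromen-4-one (5-hydroxy-7,8,3',4'-tetramethoxyflavone) | COc1ccc(-c2cc(=O)c3c(O)cc(OC)c(OC)c3o2)cc1OC | intermediate
8 | 2-(3,4-dimethoxyphenyl)-7,8-dimethoxy-4H-chromene-4,5,6-trione (ortho-quinone, formed in the flask) | COc1ccc(C2=CC(=O)C3=C(O2)C(OC)=C(OC)C(=O)C3=O)cc1OC | intermediate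
9 | pebrellin, 2-(3,4-dimethoxyphenyl)-5,6-dihydroxy-7,8-dimethoxy-4H-chromen-4-one (achiral) | COc1ccc(-c2cc(=O)c3c(O)c(O)c(OC)c(OC)c3o2)cc1OC | target

**Totals**
Total step count: 3. Longest linear sequence: 3.

**Steps most likely to fail, with fallbacks**

1. Step 3 (the proposed new ortho-oxygenation). The chelated 5-OH may bind the copper-oxygen core too weakly, or the product may poison the catalyst. The fallback uses known chemistry and sets out from 7. Duff formylation (hexamethylenetetramine, CF3CO2H, 90 °C, then aq. HCl) attacks the only free ring-A carbon and gives 2-(3,4-dimethoxyphenyl)-5-hydroxy-7,8-dimethoxy-4-oxo-4H-chromene-6-carbaldehyde F1. Dakin oxidation of this ortho-hydroxy aldehyde (30% H2O2, aq. NaOH, pyridine, rt, then dilute HCl) proceeds by aryl migration to 2-(3,4-dimethoxyphenyl)-5-hydroxy-7,8-dimethoxy-4-oxo-4H-chromen-6-yl formate F2, which is hydrolysed in the same flask. The fallback comes back to the route at 9.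

2. Step 2 (ruthenium-catalysed C5–H oxygenation). The hypervalent iodine oxidant in acid may oxidise the two dimethoxyarene rings. The fallback brings the C5 oxygen in with the starting material and sets out from 2. Commercial 1-(2-hydroxy-3,4,6-trimethoxyphenyl)ethanone F3 is condensed with 2 under the step 1 conditions. This passes through (E)-1-(2-hydroxy-3,4,6-trimethoxyphenyl)-3-(3,4-dimethoxyphenyl)prop-2-en-1-one F4 and racemic 2-(3,4-dimethoxyphenyl)-5,7,8-trimethoxychroman-4-one F5 to 2-(3,4-dimethoxyphenyl)-5,7,8-trimethoxy-4H-chromen-4-one F6. BCl3 (CH2Cl2, −78 to 0 °C) then removes only the 5-O-methyl group, through the boron chelate with the C4 carbonyl. The fallback comes back to the route at 7.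

3. Step 1 (one-pot condensation, cyclisation and dehydrogenation). The electron-rich aldehyde may condense slowly, and the hot I2/DMSO medium may give by-products. The fallback is a Baker–Venkataraman sequence and sets out from 1. Acylation with 3,4-dimethoxybenzoyl chloride (pyridine, rt) gives 6-acetyl-2,3-dimethoxyphenyl 3,4-dimethoxybenzoate F7. KOH in pyridine at 50 °C shifts the aroyl group to carbon and gives 1-(2-hydroxy-3,4-dimethoxyphenyl)-3-(3,4-dimethoxyphenyl)propane-1,3-dione F8. Cyclodehydration (H2SO4, AcOH, 100 °C) closes ring C, and the fallback comes back to the route at 5.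

**Further compounds**
F1 | step 3 | 2-(3,4-dimethoxyphenyl)-5-hydroxy-7,8-dimethoxy-4-oxo-4H-chromene-6-carbaldehyde | COc1ccc(-c2cc(=O)c3c(O)c(C=O)c(OC)c(OC)c3o2)cc1OC
F2 | step 3 | 2-(3,4-dimethoxyphenyl)-5-hydroxy-7,8-dimethoxy-4-oxo-4H-chromen-6-yl formate | COc1ccc(-c2cc(=O)c3c(O)c(OC=O)c(OC)c(OC)c3o2)cc1OC
F3 | step 2 | 1-(2-hydroxy-3,4,6-trimethoxyphenyl)ethanone (bought, not made) | CC(=O)c1c(OC)cc(OC)c(OC)c1O
F4 | step 2 | (E)-1-(2-hydroxy-3,4,6-trimethoxyphenyl)-3-(3,4-dimethoxyphenyl)prop-2-en-1-one | COc1ccc(/C=C/C(=O)c2c(OC)cc(OC)c(OC)c2O)cc1OC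
F5 | step 2 | racemic 2-(3,4-dimethoxyphenyl)-5,7,8-trimethoxychroman-4-one | COc1ccc(C2CC(=O)c3c(OC)cc(OC)c(OC)c3O2)cc1OC
F6 | step 2 | 2-(3,4-dimethoxyphenyl)-5,7,8-trimethoxy-4H-chromen-4-one | COc1ccc(-c2cc(=O)c3c(OC)cc(OC)c(OC)c3o2)cc1OC
F7 | step 1 | 6-acetyl-2,3-dimethoxyphenyl 3,4-dimethoxybenzoate | CC(=O)c1ccc(OC)c(OC)c1OC(=O)c1ccc(OC)c(OC)c1
F8 | step 1 | 1-(2-hydroxy-3,4-dimethoxyphenyl)-3-(3,4-dimethoxyphenyl)propane-1,3-dione | COc1ccc(C(=O)CC(=O)c2ccc(OC)c(OC)c2O)cc1OC
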